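**Assumptions:** the given SMILES is taken as authoritative (ring C–Br S, quaternary C S, trans-epoxide S,S, chain C–Br R). (S)-Me-CBS, the L-fructose-derived (ent-)Shi ketone and 4-hydroxy-3-methylbenzoic acid are treated as purchased.

## Retrosynthetic overview

1. Target ⇐ phenol deprotection ⇐ 15-membered ring closed last at the benzyl–cyclohexenyl C(sp3)–C(sp2) bond (intramolecular Negishi onto a tetrasubstituted enol triflate).
2. Tertiary aryl ester and chain C–Br ⇐ acylative SN2 opening of a terminal (S)-epoxide by the aroyl bromide (fragment union); both epoxides come from ent-Shi epoxidations of the geranyl chain.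
3. Enol triflate ⇐ α-methylation and triflation of a β-bromo ketone ⇐ invertive bromination of a hydroxy ketone.
4. Hydroxy ketone ⇐ catalytic enantioselective desymmetrisation of prochiral 2-geranyl-2-methylcyclohexane-1,3-dione (key step: sets the quaternary carbon and the carbinol that becomes C–Br) ⇐ 2-methylcyclohexane-1,3-dione + geranyl bromide.
5. Ring order: six-membered ring purchased and desymmetrised; terminal oxirane (transient), then internal oxirane; macrolide ring last. The arene comes from 4-hydroxy-3-methylbenzoic acid.

## Route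

**Step 1**
Reactants: 1, 2-methylcyclohexane-1,3-dione; 2, geranyl bromide [(2E)-1-bromo-3,7-dimethylocta-2,6-diene]
Product: 3, 2-[(2E)-3,7-dimethylocta-2,6-dien-1-yl]-2-methylcyclohexane-1,3-dione (achiral, prochiral)
Conditions: 1 M aq. NaOH (1 equiv), Bu4NI (cat.), rt, 24 h
Reagents that add atoms: none
Why: C-allylation (SN2) of the stabilised 1,3-dione enolate with a reactive allylic bromide; the O-alkylated by-product is separable and no stereocentre is formed.

**Step 2 (key step)**
Reactants: 3
Product: 4, (2R,3R)-2-geranyl-3-hydroxy-2-methylcyclohexan-1-one (OH cis to geranyl, trans to 2-Me)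
Conditions: (S)-Me-CBS (20 mol%), catecholborane (1.1 equiv), toluene, −78 → −50 °C
Reagents that add atoms: none
Why: Corey–Bakshi–Shibata desymmetrising reduction of the enantiotopic carbonyls; the catalyst fixes the carbinol as R (large group = quaternary carbon) and hydride adds anti to the larger geranyl arm, so the quaternary centre and C3 are set together. Catecholborane at low temperature leaves the alkenes alone.

**Step 3**
Reactants: 4
Product: 5, (2S,3S)-3-bromo-2-geranyl-2-methylcyclohexan-1-one (Br cis to 2-Me)
Conditions: PPh3, CBr4, toluene, 0 → 50 °C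
Reagents that add atoms: carbon tetrabromide, BrC(Br)(Br)Br
Why: Appel reaction; SN2 displacement of the alkoxyphosphonium with inversion gives the C–Br configuration of the target, and the adjacent ketone disfavours Wagner–Meerwein shift (α-keto cation).

**Step 4**
Reactants: 5
Product: 6, (2S,3S)-3-bromo-2-geranyl-2,6-dimethylcyclohexan-1-one (mixture at C6)
Conditions: LDA (1.05 equiv), THF, −78 °C; MeI, −78 → −40 °C
Reagents that add atoms: iodomethane, CI
Why: enolate alkylation at the only enolisable position (C6); the C6 stereocentre is destroyed in step 5, and the hindered secondary bromide is inert at −78 °C.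

**Step 5**
Reactants: 6
Product: 7, (5S,6S)-5-bromo-6-geranyl-2,6-dimethylcyclohex-1-en-1-yl trifluoromethanesulfonate
Conditions: KHMDS, THF, −78 °C; PhNTf2, −78 → 0 °C
Reagents that add atoms: N-phenyl-bis(trifluoromethanesulfonimide), FC(F)(F)S(=O)(=O)N(c1ccccc1)S(=O)(=O)C(F)(F)F
Why: enolate O-triflation; only C6–H can be removed, so the tetrasubstituted enol triflate forms regiospecifically (as for 2,2,6-trimethylcyclohexanone).

**Step 6**
Reactants: 7
Product: 8, (5S,6S)-5-bromo-6-{(2E)-5-[(2S)-3,3-dimethyloxiran-2-yl]-3-methylpent-2-en-1-yl}-2,6-dimethylcyclohex-1-en-1-yl triflate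
Conditions: ent-Shi ketone (0.3 equiv), Oxone (1.0 equiv), K2CO3, Bu4NHSO4, MeCN–DMM/aq. borate–EDTA buffer (pH 10.5), −10 °C, stopped at about 85% conversion
Reagents that add atoms: Oxone (potassium peroxymonosulfate), [K+].[O-]S(=O)(=O)OO
Why: Shi asymmetric epoxidation; the L-fructose-derived ketone gives the (S)-epoxide. The terminal alkene reacts first because the internal one carries the bulky quaternary ring on its allylic carbon, and the enol triflate is too electron-poor to react.

**Step 7**
Reactants: 9, 4-hydroxy-3-methylbenzoic acid
Product: 10, 3-methyl-4-(pivaloyloxy)benzoic acid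
Conditions: PivCl (2.2 equiv), pyridine, DMAP (cat.), CH2Cl2, 0 °C → rt; then THF/H2O, rt
Reagents that add atoms: pivaloyl chloride, CC(C)(C)C(=O)Cl
Why: phenol acylation; the mixed anhydride at the carboxyl is hydrolysed on work-up, and the electron-withdrawing pivalate later keeps the benzylic bromide from solvolysing.

**Step 8**
Reactants: 10
Product: 11, 3-(bromomethyl)-4-(pivaloyloxy)benzoic acid
Conditions: NBS (1.05 equiv), AIBN (cat.), PhCF3, 85 °C
Reagents that add atoms: N-bromosuccinimide, BrN1C(=O)CCC1=O
Why: Wohl–Ziegler benzylic bromination; the acyloxy/carboxy-substituted ring resists electrophilic ring bromination.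

**Step 9**
Reactants: 8; 11
Product: 12, (5S,6S)-5-bromo-6-{(2E,6R)-6-bromo-7-[3-(bromomethyl)-4-(pivaloyloxy)benzoyloxy]-3,7-dimethyloct-2-en-1-yl}-2,6-dimethylcyclohex-1-en-1-yl triflate
Conditions: 11, (COBr)2, DMF (cat.), CH2Cl2, 0 °C → rt, evaporate; then 8, Bu4NBr (20 mol%), 2,6-di-tert-butylpyridine (10 mol%), toluene, 0 → 40 °C
Reagents that add atoms: oxalyl bromide, BrC(=O)C(=O)Br; tetrabutylammonium bromide, CCCC[N+](CCCC)(CCCC)CCCC.[Br-]
Why: Proposed new method: halide-catalysed acylative epoxide opening in which Br− attacks the less substituted epoxide carbon in SN2 fashion (inversion, S → R) and the resulting tertiary alkoxide is trapped by the aroyl bromide, regenerating Br−; this forms the hindered tertiary ester at oxygen (no acylation of a tertiary alcohol needed) and sets the chain C–Br; closest known reaction type is the onium-halide-catalysed addition of acyl halides to epoxides giving β-halo esters with halide at the less hindered carbon.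

**Step 10**
Reactants: 12
Product: 13, (5S,6S)-5-bromo-6-({(2S,3S)-3-[(3R)-3-bromo-4-methyl-4-{[3-(bromomethyl)-4-(pivaloyloxy)benzoyl]oxy}pentyl]-3-methyloxiran-2-yl}methyl)-2,6-dimethylcyclohex-1-en-1-yl triflate
Conditions: ent-Shi ketone (0.5 equiv), Oxone (2 equiv), K2CO3, Bu4NHSO4, MeCN–DMM/aq. buffer (pH 10.5), 0 °C
Reagents that add atoms: Oxone (potassium peroxymonosulfate), [K+].[O-]S(=O)(=O)OO
Why: Shi asymmetric epoxidation of the only remaining electron-rich alkene; the same catalyst gives the (2S,3S)-trans-epoxide under catalyst control, and the aryl pivalate and deactivated benzylic bromide survive the cold buffered medium.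

**Step 11**
Reactants: 13
Product: 14, O-pivaloyl derivative of the target (15-membered macrolide with the tetrasubstituted cyclohexene in place)
Conditions: Zn dust (activated), LiCl, THF, 0 °C → rt; then slow addition (10 h) to Pd(OAc)2 (10 mol%)/SPhos (20 mol%), THF, 45 °C, final 2 mM
Reagents that add atoms: none
Why: Proposed new method: intramolecular Negishi macrocyclisation, in which zinc inserts selectively into the benzylic C–Br (the secondary alkyl bromides are inert at ≤ rt) and the benzylzinc couples with the enol triflate under high dilution; closest known reactions are intermolecular Negishi couplings of benzylzinc halides with hindered 2,6,6-trisubstituted cyclohexenyl triflates and B-alkyl Suzuki macrocyclisations; no stereocentre is formed.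

**Step 12**
Reactants: 14
Product: 15, target (CID46880797)
Conditions: K2CO3, MeOH, 0 °C → rt
Reagents that add atoms: none
Why: methanolysis of the aryl pivalate (phenoxide leaving group) is much faster than attack on the hindered tertiary-alkyl benzoate, which is further deactivated once the para-phenoxide forms; the epoxide and both secondary bromides are untouched.

## Compound list

1 | 2-methylcyclohexane-1,3-dione | CC1C(=O)CCCC1=O | starting material
2 | geranyl bromide | CC(C)=CCC/C(C)=C/CBr | starting material
3 | 2-geranyl-2-methylcyclohexane-1,3-dione | CC1(C/C=C(\C)CCC=C(C)C)C(=O)CCCC1=O | intermediate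
4 | (2R,3R)-2-geranyl-3-hydroxy-2-methylcyclohexan-1-one | C[C@]1(C/C=C(\C)CCC=C(C)C)C(=O)CCC[C@H]1O | intermediate
5 | (2S,3S)-3-bromo-2-geranyl-2-methylcyclohexan-1-one | C[C@]1(C/C=C(\C)CCC=C(C)C)C(=O)CCC[C@@H]1Br | intermediate
6 | (2S,3S)-3-bromo-2-geranyl-2,6-dimethylcyclohexan-1-one (C6 mixture) | C[C@]1(C/C=C(\C)CCC=C(C)C)C(=O)C(C)CC[C@@H]1Br | intermediate
7 | (5S,6S)-5-bromo-6-geranyl-2,6-dimethylcyclohex-1-en-1-yl triflate | C[C@]1(C/C=C(\C)CCC=C(C)C)C(OS(=O)(=O)C(F)(F)F)=C(C)CC[C@@H]1Br | intermediate
8 | terminal (S)-epoxide of 7 | C[C@]1(C/C=C(\C)CC[C@@H]2OC2(C)C)C(OS(=O)(=O)C(F)(F)F)=C(C)CC[C@@H]1Br | intermediate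
9 | 4-hydroxy-3-methylbenzoic acid | Cc1cc(C(=O)O)ccc1O | starting material
10 | 3-methyl-4-(pivaloyloxy)benzoic acid | Cc1cc(C(=O)O)ccc1OC(=O)C(C)(C)C | intermediate
11 | 3-(bromomethyl)-4-(pivaloyloxy)benzoic acid | BrCc1cc(C(=O)O)ccc1OC(=O)C(C)(C)C | intermediate
12 | (6R)-bromo tertiary aryl ester, enol triflate | C[C@]1(C/C=C(\C)CC[C@@H](Br)C(C)(C)OC(=O)c2ccc(OC(=O)C(C)(C)C)c(CBr)c2)C(OS(=O)(=O)C(F)(F)F)=C(C)CC[C@@H]1Br | intermediate
13 | (2S,3S)-epoxide of 12 | C[C@]1(C[C@@H]2O[C@@]2(C)CC[C@@H](Br)C(C)(C)OC(=O)c2ccc(OC(=O)C(C)(C)C)c(CBr)c2)C(OS(=O)(=O)C(F)(F)F)=C(C)CC[C@@H]1Br | intermediate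
14 | macrocycle, phenol as pivalate | C[C@]1(C[C@@H]2O[C@@]2(C)CC[C@@H](Br)C(C)(C)OC(=O)c2ccc(OC(=O)C(C)(C)C)c(c2)C3)C3=C(C)CC[C@@H]1Br | intermediate
15 | CID46880797 | CC1=C2Cc3cc(ccc3O)C(=O)OC(C)(C)[C@H](Br)CC[C@]3(C)O[C@H]3C[C@]2(C)[C@@H](Br)CC1 | target

## Totals and risks

Total steps: 12. Longest linear sequence: 10 (steps 1–6, 9–12).

Three steps most likely to fail:

1. **Step 9 (acylative epoxide opening).** Bromide may attack the tertiary carbon, giving the tertiary bromide and secondary ester. Fallback: switch from epoxide to alkene chemistry, i.e. intermolecular Markovnikov bromo-esterification of the terminal alkene of 7 with acid 11 and NBS. The regiochemistry is then intrinsically correct, and the C–Br configuration is controlled by a chiral Lewis-base catalyst or by separating the epimers.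
2. **Step 11 (Negishi macrocyclisation).** Ring closure at a hindered tetrasubstituted triflate may lose to protonation or homocoupling, and the epoxide is exposed to zinc salts. Fallback: move the ring closure to the ester bond. Couple 7 intermolecularly with the benzylzinc of a carboxyl-protected arene, then close the macrolide by intramolecular acyl bromide/epoxide opening and epoxidise the internal alkene last.
3. **Step 3 (Appel at a neopentylic carbinol).** E2 elimination or rearrangement may dominate over SN2. Fallback: abandon SN2 and form the ring C–Br and the quaternary centre together by a bromonium-initiated cation–olefin cyclisation of an acyclic (E)-alkene bearing an enol-silane or β-keto-ester terminator, so the ring is built with bromine already in place.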